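**Retrosynthetic overview**
- Key cut: the bond between pyranone C2 and side-chain C1′. C2 serves as the nucleophile, as a C2-zincated chromone. This α-aryloxyvinyl metal is a masked acyl anion at a carbon that is normally the electrophilic β-carbon of the enone. C1′ is a primary alkyl iodide.
- 1-Iodononacosane (C29) comes from triacontanoic acid (C30) by decarboxylative iodination.
- The chromone nucleophile comes from 5,7-bis(methoxymethoxy)chromone, made from 5,7-dihydroxychromone.
- No ring is formed. Ring A (benzene) and ring B (4-pyranone) are bought already fused. The MOM groups are removed in the coupling flask.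

Assumption: the target has no stereocentre and no stereogenic double bond, so it is achiral and there is no enantiomer to select. The side chain is read as unbranched C29H59 (formula C38H64O4).

**Step 1**
Reactants: 1 triacontanoic acid (melissic acid)
Product: 3 1-iodononacosane, via triacontanoyl hypoiodite 2 (not isolated)
Conditions: PhI(OAc)2 (1.1 equiv, two portions), I2 (1.0 equiv), cyclohexane, reflux, hν (tungsten lamp), 2 h
Reagents that add atoms: iodine, [I][I]
Why: Suárez-type iododecarboxylation (a Hunsdiecker variant), in which acetyl hypoiodite from PhI(OAc)2/I2 exchanges with the acid to give 2, light breaks its weak oxygen–iodine bond, CO2 is lost and the primary nonacosyl radical is capped by iodine much faster than it can abstract hydrogen; no stereocentre is involved.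

**Step 2**
Reactants: 4 5,7-dihydroxy-4H-chromen-4-one
Product: 5 5,7-bis(methoxymethoxy)-4H-chromen-4-one
Conditions: NaH (2.6 equiv), MOMCl (2.8 equiv), DMF, 0 °C → rt, 4 h
Reagents that add atoms: chloromethyl methyl ether (MOMCl), COCCl
Why: Twofold Williamson-type O-alkylation, in which non-nucleophilic NaH converts both phenols (including the hydrogen-bonded 5-OH) to phenoxides that displace chloride, removing the acidic protons that would quench the amide base of step 3 and placing a chelating oxygen at C5; no stereocentre is formed.

**Step 3 (key step)**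
Reactants: 5 5,7-bis(methoxymethoxy)-4H-chromen-4-one (1.3 equiv); 3 1-iodononacosane (1.0 equiv)
Product: 8 5,7-dihydroxy-2-nonacosyl-4H-chromen-4-one (target), via bis(chromon-2-yl)zinc 6 (not isolated), via bis-MOM 2-nonacosylchromone 7 (not isolated)
Conditions: TMP2Zn·2MgCl2·2LiCl (0.6 equiv per 5; TMP = 2,2,6,6-tetramethylpiperidide), THF, −30 → 0 °C, 1 h; then 3, Pd2(dba)3 (2 mol%), P(c-C5H9)3 (8 mol%), N-methylimidazole (1.2 equiv), THF/NMP 2:1, 80 °C, 14 h; then MeOH, conc. HCl (to ca. 2 M), 60 °C, 3 h
Reagents that add atoms: bis(2,2,6,6-tetramethylpiperidin-1-yl)zinc (used as its 2 MgCl2·2 LiCl complex), CC1(C)CCCC(C)(C)N1[Zn]N1C(C)(C)CCCC1(C)C – supplies only the zinc atom of 6; no reagent atom other than hydrogen ends up in 7 or 8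
Why: Lewis-acid-triggered deprotonative zincation, alkyl Negishi cross-coupling and acetal cleavage in one flask, in which MgCl2 chelated between C4=O and the 5-oxygen blocks carbonyl-directed C3 metalation and acidifies C2–H so the hindered amide gives the polarity-reversed C2 nucleophile 6 (C2-zincated chromones are known in Negishi arylations), the electron-rich zerovalent palladium–tricyclopentylphosphine catalyst (known to couple alkenyl- and arylzincs with primary alkyl iodides) takes up the iodide by an SN2-type oxidative addition and eliminates the sp2–sp3 bond faster than β-hydride loss at a temperature where waxy 3 dissolves, and warm HCl/MeOH removes both MOM groups while methanol traps the formaldehyde unit; no stereocentre is formed.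

**Compound list**
1 | triacontanoic acid (melissic acid) | CCCCCCCCCCCCCCCCCCCCCCCCCCCCCC(=O)O | starting material
2 | triacontanoyl hypoiodite | CCCCCCCCCCCCCCCCCCCCCCCCCCCCCC(=O)OI | intermediate
3 | 1-iodononacosane | CCCCCCCCCCCCCCCCCCCCCCCCCCCCCI | intermediate
4 | 5,7-dihydroxy-4H-chromen-4-one | O=c1ccoc2cc(O)cc(O)c12 | starting material
5 | 5,7-bis(methoxymethoxy)-4H-chromen-4-one | COCOc1cc(OCOC)c2c(=O)ccoc2c1 | intermediate
6 | bis[5,7-bis(methoxymethoxy)-4-oxo-4H-chromen-2-yl]zinc | COCOc1cc(OCOC)c2c(=O)cc([Zn]c3cc(=O)c4c(OCOC)cc(OCOC)cc4o3)oc2c1 | intermediate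
7 | 5,7-bis(methoxymethoxy)-2-nonacosyl-4H-chromen-4-one | CCCCCCCCCCCCCCCCCCCCCCCCCCCCCc1cc(=O)c2c(OCOC)cc(OCOC)cc2o1 | intermediate
8 | 5,7-dihydroxy-2-nonacosyl-4H-chromen-4-one | CCCCCCCCCCCCCCCCCCCCCCCCCCCCCc1cc(=O)c2c(O)cc(O)cc2o1 | target

**Totals**
Total steps: 3. Longest linear sequence: 2 (4 → 5 → 8, or 1 → 3 → 8).

**Steps most likely to fail**

1. Step 3.
   - Risks: some metalation at C3 or on ring A; slow transmetalation of the electron-poor zinc reagent; β-hydride elimination to 1-nonacosene; and no direct precedent for pairing a C2-zincated chromone with an unactivated alkyl iodide.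
   - Fallback, setting out from 5 and coming back at 7: 5 is zincated to 6 as before, but the flask is quenched with I2 to isolate 2-iodo-5,7-bis(methoxymethoxy)-4H-chromen-4-one F5. Its regiochemistry is confirmed by NMR (loss of the C2–H signal).
   - F5 and 3 are then joined as two electrophiles in a nickel-catalysed reductive cross-electrophile coupling (NiI2, 4,4′-di-tert-butyl-2,2′-bipyridine, zinc powder, N,N-dimethylacetamide, 60 °C). The nonacosyl radical formed from 3 is captured by the chromon-2-yl-nickel species.
   - This gives 7, which is treated with HCl/MeOH as in step 3.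

2. Step 1.
   - Risks: low solubility of the C30 acid; formation of nonacosyl triacontanoate; and stray iodination along the chain.
   - Fallback, setting out from 1 and coming back at 7: 1 is condensed with N-hydroxyphthalimide (N,N′-diisopropylcarbodiimide, catalytic DMAP, warm CH2Cl2/THF) to give 1,3-dioxoisoindolin-2-yl triacontanoate F1.
   - F1 replaces 3 as the C29 electrophile toward zinc reagent 6 under NiCl2·6H2O/4,4′-di-tert-butyl-2,2′-bipyridine in THF/DMF at 25–40 °C. Single-electron reduction of the ester releases CO2 and phthalimide, and the nonacosyl radical is coupled on nickel to give 7.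

3. Step 2.
   - Risks: the chelated 5-OH may stay unalkylated, or the C2-unsubstituted pyranone may open under base.
   - Fallback, setting out from 4 and coming back at 8, at the cost of one more step: 4 is permethylated (MeI, K2CO3, DMF, 40 °C) to 5,7-dimethoxy-4H-chromen-4-one F2.
   - F2 is zincated as in step 3 to bis(5,7-dimethoxy-4-oxo-4H-chromen-2-yl)zinc F3.
   - F3 is coupled with 3 under the same palladium conditions to give 5,7-dimethoxy-2-nonacosyl-4H-chromen-4-one F4, which is isolated.
   - Both ethers are then cleaved with BBr3 (CH2Cl2, −78 °C → rt) to give 8.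

**Further compounds**
F1 | step 1 | 1,3-dioxoisoindolin-2-yl triacontanoate | CCCCCCCCCCCCCCCCCCCCCCCCCCCCCC(=O)ON1C(=O)c2ccccc2C1=O
F2 | step 2 | 5,7-dimethoxy-4H-chromen-4-one | COc1cc(OC)c2c(=O)ccoc2c1
F3 | step 2 | bis(5,7-dimethoxy-4-oxo-4H-chromen-2-yl)zinc | COc1cc(OC)c2c(=O)cc([Zn]c3cc(=O)c4c(OC)cc(OC)cc4o3)oc2c1
F4 | step 2 | 5,7-dimethoxy-2-nonacosyl-4H-chromen-4-one | CCCCCCCCCCCCCCCCCCCCCCCCCCCCCc1cc(=O)c2c(OC)cc(OC)cc2o1
F5 | step 3 | 2-iodo-5,7-bis(methoxymethoxy)-4H-chromen-4-one | COCOc1cc(OCOC)c2c(=O)cc(I)oc2c1
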